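**Remark on the reading of the target.** The SMILES is read as (−)-epigallocatechin 3-O-gallate-(4β→8)-(−)-epigallocatechin: upper unit 2R,3R,4R (2,3-cis, 3,4-trans), lower unit 2'R,3'R. Upper unit: rings A (benzo), C (pyran), B (2-aryl). Lower unit: rings D, F, E, with primed locants.

## Structural features

The target is a B-type prodelphinidin: two 2-arylchroman (flavan-3-ol) units joined by a single C(sp3)–C(sp2) bond from C4 of ring C to C8' of ring D. Ring C carries three contiguous stereocentres, C2, C3 and C4 (all R), with the 2-aryl and 3-acyloxy groups cis and the 3-acyloxy and 4-aryl groups trans; ring F carries C2' and C3' (both R, cis). The C3 oxygen of the upper unit bears a galloyl ester, whereas the C3' hydroxyl of the lower unit is free, so the two secondary alcohols must be told apart. Fragile elements are the thirteen phenols (three pyrogallol rings, sensitive to air and base), the ester (migration, hydrolysis), the benzylic C2–O1 and C2'–O1' ring bonds (epimerisation under base) and the acid-labile C4–C8' bond. The real difficulty is the crowded C4–C8' junction: it must sit at C8' and not at C6', trans to the C3 oxygen, and must be made without the oligomerisation that threatens when both partners are nucleophilic flavans; the less stable 2,3-cis relationship has to be kept in both units. The key step exploits the fact that C4 is benzylic to two phloroglucinol-type rings, ring A through C4a and ring D through C8'. A cation at C4 can therefore be carried by ring D of a lower unit that is already attached, and ring A, still a 3,5-dioxygenated phenyl ether with two equivalent ortho carbons, can close ring C on it (C4–C4a) under the control of C2 and C3.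

## Logic of the disconnections

**22 ⇒ 21.** The fourteen O–CH2Ph bonds are cut (thirteen phenolic, one at the C3' oxygen). Benzyl ethers are the only groups that mask pyrogallol rings through organometallic and Lewis-acid steps and still leave under neutral conditions. The gain is that all earlier chemistry is done on air-stable, soluble material. The demand is that one hydrogenolysis spares the ester, the benzylic ring C–O bonds and the C4–C8' bond.

**21 ⇒ 19 (key).** The C4–C4a bond is cut, which opens ring C. The cut is placed here because the C4 cation can be stabilised by ring D instead of ring A, so the roles of the usual coupling are reversed and the ring closure becomes intramolecular. The gain is large: ring C, the C4 stereocentre and every question of which nucleophilic carbon meets C4 disappear, and 19 is an acyclic three-carbon chain on C8' of a finished lower unit. The demands are ionisation at C4 only, closure trans to the C3 oxygen, and survival of C2 and C3.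

**19 ⇒ 12 + 16.** The C4–C8' bond is cut as a carbonyl addition. The position of the bromine in 16 fixes the 4→8 constitution, and the configuration of the new carbinol carbon need not be controlled because it is ionised afterwards. The gain is two fragments of similar size, used in equimolar amounts. The demand is an aryl metal that adds to the aldehyde of 12 without attacking its ester or enolising it.

**12 ⇒ 10 ⇒ 8 + 9.** The aldehyde is drawn from a terminal alkene (one carbon lost) and the ester C–O bond is cut. A vinyl group is an aldehyde that survives base and aryl ether formation, and 8 has a single hydroxyl group, so the galloyl group lands on the future C3 oxygen without any selectivity problem. The demand is an oxidative cleavage that spares electron-rich arenes and the centre α to the new aldehyde.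

**8 ⇒ 6 ⇒ 4 + 5.** The O1–C8a bond (oxygen to aryl carbon) and the acetal on the C3 oxygen are cut. Forming the ether at the aryl carbon, not at C2, leaves the benzylic stereocentre untouched, so the syn relationship of 4 becomes the 2,3-cis relationship of ring C with retention. The demand is C–O coupling of a hindered secondary benzylic alcohol.

**4 ⇒ 1 + 2.** The C2–C3 bond is cut. Both oxygen-bearing stereocentres of ring C arise in one reagent-controlled event, with the two oxygens already differentiated (free hydroxyl on the future C2, acetal on the future C3) and C4 present as a masked aldehyde. The demand is syn and enantio control from the reagent.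

**16 ⇒ 15 ⇒ 14 ⇒ 13.** The C8'–Br bond and six O–benzyl bonds are cut. 13 is bought with C2' and C3' in place, and bromination marks the carbon that will carry the interflavan bond. The demand is C8' over C6' selectivity in the halogenation and no epimerisation at C2' during benzylation.

## Other disconnections considered

**Alternative 1:** the first plan to come to mind cuts C4–C8' with the cation on the upper unit. Commercial (−)-epigallocatechin 3-O-gallate A1 would be perbenzylated and oxidised at C4 (DDQ, MeOH) to the 4β-methoxy ether A2; TMSOTf coupling of A2 with an excess of 15 would give 21, and hydrogenolysis 22. This is the shortest plan (about five steps). It is not chosen because its selectivity is statistical and not structural: both partners have free nucleophilic ring carbons, so 15 must be used in several-fold excess to hold back self-condensation of A2 and chain growth, and the 4→6 isomer is only disfavoured, not excluded. The chosen plan pays about six more steps for a constitution fixed by a bromine atom and an equimolar union.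

**Alternative 2:** cut O1–C2 and C3–C4 of ring C together. Addition of 17 to a salicylaldehyde-type ring A aldehyde would give the diaryl carbinol A3; acid would turn A3 into an ortho-quinone methide, and a hetero-Diels–Alder reaction with the Z-enol gallate A4 would set C2, C3 and C4 in one event. It is attractive on paper but needs three selectivities at once. The Z-dienophile must approach exo to give the 3,4-trans isomer. A stepwise cationic path would let the benzylic cation rotate and drift to the more stable 2,3-trans series. Face selection would rest on the remote stereocentres of ring F. The polarisation of an enol ester also competes with that of the styrene, which could lead to the isoflavan regiochemistry. The chosen key step has one stereocentre to set, next to two that are already fixed.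

**Alternative 3:** cut C4–C8' with reversed polarity at C4. Oxidation of 14 would give the flavan-3-one A5; Pd-catalysed α-arylation of its enolate with 16, hydride reduction with LiBH(s-Bu)3 and acylation with 9 would follow. It is not chosen because C2–H of A5 is both benzylic and α to the ketone, so the basic arylation is expected to erode C2; the aryl bromide is di-ortho-substituted and the enolate carbon is peri-hindered; and the hydride would have to choose between a face blocked by the 2-aryl group and one blocked by the 4-aryl group. In the chosen plan C2 and C3 are set once, in step 1, and are never adjacent to a carbonyl group inside the ring.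

Key step: step 10

**Assumption (availability).** Compounds 2, 5 and 9 are taken as catalogue items. If they are not, acetalisation of allyl alcohol, benzylation of 5-bromoresorcinol and chlorination of the commercial acid each add one routine step.

## Route

Step 1
Reactants: 1 3,4,5-tris(benzyloxy)benzaldehyde; 2 allyl methoxymethyl ether
Product: 4 (1R,2R)-2-(methoxymethoxy)-1-[3,4,5-tris(benzyloxy)phenyl]but-3-en-1-ol, via (Z)-alkoxyallyl diisopinocampheylborane 3 (not isolated)
Conditions: 2, s-BuLi, THF, −78 °C; (−)-Ipc2BOMe [from (+)-α-pinene]; BF3·OEt2; 1, −78 °C → rt; NaOH, H2O2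
Reagents that add atoms: none
Why: Brown asymmetric γ-alkoxyallylboration; borane 3 adds through a closed chair (Zimmerman–Traxler) transition state, so its Z geometry becomes the syn relationship of the two oxygen-bearing carbons, and the isopinocampheyl groups should direct the allyl unit to the si face of 1, as in the parent allyl series, to give the (1R,2R) isomer; these centres are the future C2 and C3 of ring C.

Step 2
Reactants: 4 (1R,2R)-2-(methoxymethoxy)-1-[3,4,5-tris(benzyloxy)phenyl]but-3-en-1-ol; 5 1,3-bis(benzyloxy)-5-bromobenzene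
Product: 6 5-{(1R,2R)-1-[3,5-bis(benzyloxy)phenoxy]-2-(methoxymethoxy)but-3-en-1-yl}-1,2,3-tris(benzyloxy)benzene
Conditions: 5 (1.5 equiv), CuI (10 mol %), 3,4,7,8-tetramethyl-1,10-phenanthroline (20 mol %), Cs2CO3, toluene, 110 °C
Reagents that add atoms: none
Why: Ullmann-type copper-catalysed C–O coupling of a secondary benzylic alcohol with an aryl bromide; the new bond is made at oxygen and no bond to the carbinol carbon is broken, so the future C2 is carried over with retention, and the acetal, the alkene and the benzyl ethers are inert to carbonate base.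

Step 3
Reactants: 6 5-{(1R,2R)-1-[3,5-bis(benzyloxy)phenoxy]-2-(methoxymethoxy)but-3-en-1-yl}-1,2,3-tris(benzyloxy)benzene
Product: 8 (1R,2R)-1-[3,5-bis(benzyloxy)phenoxy]-1-[3,4,5-tris(benzyloxy)phenyl]but-3-en-2-ol, via alkoxymethyl bipyridinium triflate 7 (not isolated)
Conditions: TMSOTf, 2,2'-bipyridyl, CH2Cl2, 0 °C → rt; then H2O
Reagents that add atoms: none
Why: Near-neutral cleavage of a methoxymethyl ether; the TMSOTf–bipyridyl pair converts the acetal into pyridinium salt 7, which water hydrolyses to the alcohol, and since no free Brønsted acid is present the neighbouring benzyl aryl ether and the benzyl ethers are expected to stay intact; no stereocentre is touched.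

Step 4
Reactants: 8 (1R,2R)-1-[3,5-bis(benzyloxy)phenoxy]-1-[3,4,5-tris(benzyloxy)phenyl]but-3-en-2-ol; 9 3,4,5-tris(benzyloxy)benzoyl chloride
Product: 10 (1R,2R)-1-[3,5-bis(benzyloxy)phenoxy]-1-[3,4,5-tris(benzyloxy)phenyl]but-3-en-2-yl 3,4,5-tris(benzyloxy)benzoate
Conditions: 9, Et3N, DMAP (cat.), CH2Cl2, 0 °C → rt
Reagents that add atoms: none
Why: DMAP-catalysed acylation of a secondary alcohol by an aroyl chloride, the usual way to place a protected galloyl group; 8 has one hydroxyl group only, so the site of galloylation is settled here for the whole synthesis.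

Step 5
Reactants: 10 (1R,2R)-1-[3,5-bis(benzyloxy)phenoxy]-1-[3,4,5-tris(benzyloxy)phenyl]but-3-en-2-yl 3,4,5-tris(benzyloxy)benzoate
Product: 12 (1R,2S)-1-[3,5-bis(benzyloxy)phenoxy]-3-oxo-1-[3,4,5-tris(benzyloxy)phenyl]propan-2-yl 3,4,5-tris(benzyloxy)benzoate, via vicinal diol 11 (not isolated)
Conditions: OsO4 (2 mol %), NaIO4, 2,6-lutidine, dioxane–H2O, 0 °C → rt
Reagents that add atoms: osmium tetroxide, O=[Os](=O)(=O)=O (catalytic carrier of the oxygen atom); sodium periodate, [Na+].[O-]I(=O)(=O)=O (stoichiometric oxygen source)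
Why: Lemieux–Johnson oxidation, that is dihydroxylation of the monosubstituted alkene and periodate cleavage of diol 11; 2,6-lutidine keeps the medium near neutral so that the α-acyloxy aldehyde should neither epimerise nor lose the β-aryloxy group, the electron-rich arenes that ozone would attack are spared, and 12 is used without chromatography (the descriptor changes from R to S only because CHO outranks the neighbouring carbon).

Step 6
Reactants: 13 (−)-epigallocatechin
Product: 14 (2R,3R)-5,7-bis(benzyloxy)-2-[3,4,5-tris(benzyloxy)phenyl]chroman-3-ol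
Conditions: BnBr, K2CO3, DMF, −10 °C → rt, Ar
Reagents that add atoms: benzyl bromide, BrCc1ccccc1
Why: Williamson etherification of the five phenols; carbonate deprotonates phenols but not the secondary alcohol, and low temperature with exclusion of air limits C-benzylation and base-induced epimerisation at C2.

Step 7
Reactants: 14 (2R,3R)-5,7-bis(benzyloxy)-2-[3,4,5-tris(benzyloxy)phenyl]chroman-3-ol
Product: 15 (2R,3R)-3,5,7-tris(benzyloxy)-2-[3,4,5-tris(benzyloxy)phenyl]chromane
Conditions: NaH, BnBr, DMF, 0 °C → rt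
Reagents that add atoms: benzyl bromide, BrCc1ccccc1
Why: Williamson etherification of the remaining secondary alcohol through its sodium alkoxide; with all phenols capped no quinone methide pathway is open, so C2 and C3 are configurationally safe.

Step 8
Reactants: 15 (2R,3R)-3,5,7-tris(benzyloxy)-2-[3,4,5-tris(benzyloxy)phenyl]chromane
Product: 16 (2R,3R)-3,5,7-tris(benzyloxy)-8-bromo-2-[3,4,5-tris(benzyloxy)phenyl]chromane
Conditions: NBS, CH2Cl2, −78 → 0 °C
Reagents that add atoms: N-bromosuccinimide, O=C1CCC(=O)N1Br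
Why: Electrophilic aromatic bromination; 5,7-di-O-benzyl flavans are known to brominate at C8 in preference to C6, one equivalent at low temperature avoids dibromination and attack on the less activated ring, and the bromine marks the carbon that will carry the interflavan bond.

Step 9
Reactants: 16 (2R,3R)-3,5,7-tris(benzyloxy)-8-bromo-2-[3,4,5-tris(benzyloxy)phenyl]chromane; 12 (1R,2S)-1-[3,5-bis(benzyloxy)phenoxy]-3-oxo-1-[3,4,5-tris(benzyloxy)phenyl]propan-2-yl 3,4,5-tris(benzyloxy)benzoate
Product: 19 (1RS,2R,3R)-3-[3,5-bis(benzyloxy)phenoxy]-1-hydroxy-1-{(2R,3R)-3,5,7-tris(benzyloxy)-2-[3,4,5-tris(benzyloxy)phenyl]chroman-8-yl}-3-[3,4,5-tris(benzyloxy)phenyl]propan-2-yl 3,4,5-tris(benzyloxy)benzoate, via aryllithium 17 (not isolated), via aryl cerium dichloride 18 (not isolated)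
Conditions: 16, t-BuLi (2 equiv), THF, −78 °C; CeCl3, −78 °C; 12, −78 °C; AcOH, −78 °C
Reagents that add atoms: none
Why: Bromine–lithium exchange (the second equivalent of t-BuLi destroys t-BuBr), transmetalation to the organocerium reagent and 1,2-addition to the aldehyde; the weakly basic, oxophilic cerium reagent should add to the aldehyde faster than it enolises it or attacks the aryl ester, the cold acidic quench is meant to prevent 1,2-acyl migration, and the configuration of the new carbinol carbon is irrelevant because step 10 ionises it.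

Step 10
Reactants: 19 (1RS,2R,3R)-3-[3,5-bis(benzyloxy)phenoxy]-1-hydroxy-1-{(2R,3R)-3,5,7-tris(benzyloxy)-2-[3,4,5-tris(benzyloxy)phenyl]chroman-8-yl}-3-[3,4,5-tris(benzyloxy)phenyl]propan-2-yl 3,4,5-tris(benzyloxy)benzoate
Product: 21 (2R,3R,4R)-5,7-bis(benzyloxy)-2-[3,4,5-tris(benzyloxy)phenyl]-4-{(2R,3R)-3,5,7-tris(benzyloxy)-2-[3,4,5-tris(benzyloxy)phenyl]chroman-8-yl}chroman-3-yl 3,4,5-tris(benzyloxy)benzoate, via benzylic cation 20 (not isolated)
Conditions: BF3·OEt2 (0.3 equiv), 4 Å MS, CH2Cl2, −78 → −30 °C; aq. NaHCO3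
Reagents that add atoms: none
Why: BF3 ionises the C4 hydroxyl of either epimer of 19 to the same cation 20, which is stabilised as a quinone-methide-type ion by the three oxygens on ring D (O1', O5', O7'), so this carbinol should ionise far more readily than the C2–O1 benzyl aryl ether. The closest known reaction type is the acid-mediated Friedel–Crafts cyclisation of 1-aryl-3-aryloxypropan-1-ols to 4-arylchromans. Ring C closes by 6-exo-trig attack of an ortho carbon of the 3,5-bis(benzyloxy)phenoxy group on the exocyclic cationic carbon; that carbon is activated by three oxygens, the two ortho sites are equivalent, and the para site cannot reach, so there is no regiochemical choice. The only new stereocentre, C4, is controlled by C3: the galloyl carbonyl oxygen can bridge the cation as the less crowded trans-4,5-disubstituted 1,3-dioxolan-2-ylium ion, and ring A displaces it from the opposite face, which gives the 3,4-trans (4R) isomer. The open cation should lead to the same isomer, because the two transition states for the 3,4-cis product suffer either from a 1,3-diaxial clash of the 2-aryl and 4-aryl groups or from peri strain between a pseudo-equatorial 4-aryl group and the C5 benzyloxy group. The selectivity needed is ring A over ring B (which could close a five-membered carbocycle); it is secured by the much higher nucleophilicity of the phloroglucinol-type ring A and by the six-membered transition state. Because the C4–C8' bond exists before the cation forms, the 4→8 constitution is fixed and no excess flavan nucleophile is present that could start oligomers.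

Step 11
Reactants: 21 (2R,3R,4R)-5,7-bis(benzyloxy)-2-[3,4,5-tris(benzyloxy)phenyl]-4-{(2R,3R)-3,5,7-tris(benzyloxy)-2-[3,4,5-tris(benzyloxy)phenyl]chroman-8-yl}chroman-3-yl 3,4,5-tris(benzyloxy)benzoate
Product: 22 (2R,3R,4R)-5,7-dihydroxy-2-(3,4,5-trihydroxyphenyl)-4-[(2R,3R)-3,5,7-trihydroxy-2-(3,4,5-trihydroxyphenyl)chroman-8-yl]chroman-3-yl 3,4,5-trihydroxybenzoate
Conditions: H2 (1 atm), Pd(OH)2/C, THF–MeOH–H2O, rt
Reagents that add atoms: none
Why: Hydrogenolysis of all fourteen benzyl ethers under neutral conditions; the aryl ester, the benzylic C–O bonds of both pyran rings and the acid-labile interflavan bond are expected to survive, no stereocentre is affected, and filtration under inert gas followed by lyophilisation protects the pyrogallol rings from air.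

## Compound list

1 | 3,4,5-tris(benzyloxy)benzaldehyde | O=Cc1cc(OCc2ccccc2)c(OCc2ccccc2)c(OCc2ccccc2)c1 | starting material
2 | allyl methoxymethyl ether, 3-(methoxymethoxy)prop-1-ene | C=CCOCOC | starting material
3 | B-[(Z)-3-(methoxymethoxy)prop-2-en-1-yl]diisopinocampheylborane, both isopinocampheyl groups from (+)-α-pinene (formed in situ) | COCO/C=C\CB([C@@H]1C[C@@H]2C[C@@H](C2(C)C)[C@H]1C)[C@@H]1C[C@@H]2C[C@@H](C2(C)C)[C@H]1C | intermediate
4 | (1R,2R)-2-(methoxymethoxy)-1-[3,4,5-tris(benzyloxy)phenyl]but-3-en-1-ol | C=C[C@@H](OCOC)[C@H](O)c1cc(OCc2ccccc2)c(OCc2ccccc2)c(OCc2ccccc2)c1 | intermediate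
5 | 1,3-bis(benzyloxy)-5-bromobenzene | Brc1cc(OCc2ccccc2)cc(OCc2ccccc2)c1 | starting material
6 | 5-{(1R,2R)-1-[3,5-bis(benzyloxy)phenoxy]-2-(methoxymethoxy)but-3-en-1-yl}-1,2,3-tris(benzyloxy)benzene | C=C[C@@H](OCOC)[C@H](Oc1cc(OCc2ccccc2)cc(OCc2ccccc2)c1)c1cc(OCc2ccccc2)c(OCc2ccccc2)c(OCc2ccccc2)c1 | intermediate
7 | 1-({[(1R,2R)-1-[3,5-bis(benzyloxy)phenoxy]-1-[3,4,5-tris(benzyloxy)phenyl]but-3-en-2-yl]oxy}methyl)-2-(pyridin-2-yl)pyridinium triflate (formed in situ) | C=C[C@@H](OC[n+]1ccccc1-c1ccccn1)[C@H](Oc1cc(OCc2ccccc2)cc(OCc2ccccc2)c1)c1cc(OCc2ccccc2)c(OCc2ccccc2)c(OCc2ccccc2)c1.[O-]S(=O)(=O)C(F)(F)F | intermediate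
8 | (1R,2R)-1-[3,5-bis(benzyloxy)phenoxy]-1-[3,4,5-tris(benzyloxy)phenyl]but-3-en-2-ol | C=C[C@@H](O)[C@H](Oc1cc(OCc2ccccc2)cc(OCc2ccccc2)c1)c1cc(OCc2ccccc2)c(OCc2ccccc2)c(OCc2ccccc2)c1 | intermediate
9 | 3,4,5-tris(benzyloxy)benzoyl chloride | O=C(Cl)c1cc(OCc2ccccc2)c(OCc2ccccc2)c(OCc2ccccc2)c1 | starting material
10 | (1R,2R)-1-[3,5-bis(benzyloxy)phenoxy]-1-[3,4,5-tris(benzyloxy)phenyl]but-3-en-2-yl 3,4,5-tris(benzyloxy)benzoate | C=C[C@@H](OC(=O)c1cc(OCc2ccccc2)c(OCc2ccccc2)c(OCc2ccccc2)c1)[C@H](Oc1cc(OCc2ccccc2)cc(OCc2ccccc2)c1)c1cc(OCc2ccccc2)c(OCc2ccccc2)c(OCc2ccccc2)c1 | intermediate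
11 | (1R,2R,3RS)-1-[3,5-bis(benzyloxy)phenoxy]-3,4-dihydroxy-1-[3,4,5-tris(benzyloxy)phenyl]butan-2-yl 3,4,5-tris(benzyloxy)benzoate (formed in situ) | OCC(O)[C@@H](OC(=O)c1cc(OCc2ccccc2)c(OCc2ccccc2)c(OCc2ccccc2)c1)[C@H](Oc1cc(OCc2ccccc2)cc(OCc2ccccc2)c1)c1cc(OCc2ccccc2)c(OCc2ccccc2)c(OCc2ccccc2)c1 | intermediate
12 | (1R,2S)-1-[3,5-bis(benzyloxy)phenoxy]-3-oxo-1-[3,4,5-tris(benzyloxy)phenyl]propan-2-yl 3,4,5-tris(benzyloxy)benzoate | O=C[C@@H](OC(=O)c1cc(OCc2ccccc2)c(OCc2ccccc2)c(OCc2ccccc2)c1)[C@H](Oc1cc(OCc2ccccc2)cc(OCc2ccccc2)c1)c1cc(OCc2ccccc2)c(OCc2ccccc2)c(OCc2ccccc2)c1 | intermediate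
13 | (−)-epigallocatechin, (2R,3R)-2-(3,4,5-trihydroxyphenyl)chromane-3,5,7-triol | O[C@@H]1Cc2c(O)cc(O)cc2O[C@@H]1c1cc(O)c(O)c(O)c1 | starting material
14 | (2R,3R)-5,7-bis(benzyloxy)-2-[3,4,5-tris(benzyloxy)phenyl]chroman-3-ol | O[C@@H]1Cc2c(OCc3ccccc3)cc(OCc3ccccc3)cc2O[C@@H]1c1cc(OCc2ccccc2)c(OCc2ccccc2)c(OCc2ccccc2)c1 | intermediate
15 | (2R,3R)-3,5,7-tris(benzyloxy)-2-[3,4,5-tris(benzyloxy)phenyl]chromane | C(O[C@@H]1Cc2c(OCc3ccccc3)cc(OCc3ccccc3)cc2O[C@@H]1c1cc(OCc2ccccc2)c(OCc2ccccc2)c(OCc2ccccc2)c1)c1ccccc1 | intermediate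
16 | (2R,3R)-3,5,7-tris(benzyloxy)-8-bromo-2-[3,4,5-tris(benzyloxy)phenyl]chromane | C(O[C@@H]1Cc2c(OCc3ccccc3)cc(OCc3ccccc3)c(Br)c2O[C@@H]1c1cc(OCc2ccccc2)c(OCc2ccccc2)c(OCc2ccccc2)c1)c1ccccc1 | intermediate
17 | 8-lithio derivative of 15 (formed in situ) | C(O[C@@H]1Cc2c(OCc3ccccc3)cc(OCc3ccccc3)c([Li])c2O[C@@H]1c1cc(OCc2ccccc2)c(OCc2ccccc2)c(OCc2ccccc2)c1)c1ccccc1 | intermediate
18 | 8-(dichlorocerio) derivative of 15, ArCeCl2 (formed in situ) | C(O[C@@H]1Cc2c(OCc3ccccc3)cc(OCc3ccccc3)c([Ce](Cl)Cl)c2O[C@@H]1c1cc(OCc2ccccc2)c(OCc2ccccc2)c(OCc2ccccc2)c1)c1ccccc1 | intermediate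
19 | (1RS,2R,3R)-3-[3,5-bis(benzyloxy)phenoxy]-1-hydroxy-1-{(2R,3R)-3,5,7-tris(benzyloxy)-2-[3,4,5-tris(benzyloxy)phenyl]chroman-8-yl}-3-[3,4,5-tris(benzyloxy)phenyl]propan-2-yl 3,4,5-tris(benzyloxy)benzoate (C1 epimers) | OC(c1c(OCc3ccccc3)cc(OCc3ccccc3)c2C[C@@H](OCc3ccccc3)[C@@H](c3cc(OCc4ccccc4)c(OCc4ccccc4)c(OCc4ccccc4)c3)Oc12)[C@@H](OC(=O)c1cc(OCc2ccccc2)c(OCc2ccccc2)c(OCc2ccccc2)c1)[C@H](Oc1cc(OCc2ccccc2)cc(OCc2ccccc2)c1)c1cc(OCc2ccccc2)c(OCc2ccccc2)c(OCc2ccccc2)c1 | intermediate
20 | C1 cation of 19 (future C4), drawn open; in equilibrium with its galloyl-bridged 1,3-dioxolan-2-ylium form (formed in situ) | [CH+](c1c(OCc3ccccc3)cc(OCc3ccccc3)c2C[C@@H](OCc3ccccc3)[C@@H](c3cc(OCc4ccccc4)c(OCc4ccccc4)c(OCc4ccccc4)c3)Oc12)[C@@H](OC(=O)c1cc(OCc2ccccc2)c(OCc2ccccc2)c(OCc2ccccc2)c1)[C@H](Oc1cc(OCc2ccccc2)cc(OCc2ccccc2)c1)c1cc(OCc2ccccc2)c(OCc2ccccc2)c(OCc2ccccc2)c1 | intermediate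
21 | (2R,3R,4R)-5,7-bis(benzyloxy)-2-[3,4,5-tris(benzyloxy)phenyl]-4-{(2R,3R)-3,5,7-tris(benzyloxy)-2-[3,4,5-tris(benzyloxy)phenyl]chroman-8-yl}chroman-3-yl 3,4,5-tris(benzyloxy)benzoate | O=C(O[C@@H]1[C@@H](c2c(OCc4ccccc4)cc(OCc4ccccc4)c3c2O[C@H](c2cc(OCc4ccccc4)c(OCc4ccccc4)c(OCc4ccccc4)c2)[C@H](OCc4ccccc4)C3)c2c(OCc4ccccc4)cc(OCc4ccccc4)cc2O[C@@H]1c1cc(OCc4ccccc4)c(OCc4ccccc4)c(OCc4ccccc4)c1)c1cc(OCc4ccccc4)c(OCc4ccccc4)c(OCc4ccccc4)c1 | intermediate
22 | (2R,3R,4R)-5,7-dihydroxy-2-(3,4,5-trihydroxyphenyl)-4-[(2R,3R)-3,5,7-trihydroxy-2-(3,4,5-trihydroxyphenyl)chroman-8-yl]chroman-3-yl 3,4,5-trihydroxybenzoate | O=C(O[C@@H]1[C@@H](c2c(O)cc(O)c3c2O[C@H](c2cc(O)c(O)c(O)c2)[C@H](O)C3)c2c(O)cc(O)cc2O[C@@H]1c1cc(O)c(O)c(O)c1)c1cc(O)c(O)c(O)c1 | target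

## Step count and least certain steps

Total step count: 11. Longest linear sequence: 8 steps (steps 1–5, 9, 10, 11); steps 6–8 form the second branch.

**Step 10 (key step).** The most likely failure is loss of control at the cation stage: elimination of the C3 hydrogen to an enol ester, closure of a five-membered carbocycle through ring B, or erosion of the 3,4-trans preference if the bridged ion does not form. The cause is that the ring-D-stabilised cation is long-lived and has several nucleophilic sites within reach. The fallback reverses the order in which the two aryl groups are attached to C4. It sets out from 12 and 15. Aldehyde 12, treated alone with BF3·OEt2 at −78 °C, should undergo the six-membered Friedel–Crafts hydroxyalkylation by ring A to give the flavan-4-ol gallate F1. TMSOTf-mediated coupling of F1 with an excess of 15 should then give the 3,4-trans product through the galloyl-bridged ring-C cation, with the 4→8 link resting on the inherent preference of ring D. The fallback returns to the route at 21.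

**Step 9.** The most likely failures are attack of the aryl metal on the gallate carbonyl, enolisation of 12 followed by loss of the aryloxide or epimerisation of the α-carbon, and 1,2-acyl migration in the metal alkoxide before the quench. The di-ortho-substituted aryl metal adds slowly, which gives these processes time; the lability of 12 itself (step 5) adds to the risk. The fallback defers the ester and sets out from 8. Silylation (TBSOTf, 2,6-lutidine) would give the silyl ether F2, and OsO4/NaIO4 cleavage the α-silyloxy aldehyde F3, which tolerates the plain aryllithium 17 and would give the carbinol F4. BF3·OEt2 would then close ring C to the 3-O-silyl dimer F5, now relying on the conformational argument alone for the 3,4-trans outcome. TBAF would free the C3 alcohol F6, the only hydroxyl group in the molecule, and acylation with 9 returns to the route at 21.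

**Step 2.** The most likely failure is low conversion or oxidation of the benzylic alkoxide by β-hydride loss at copper, because the alcohol is secondary, benzylic and next to a branched carbon and the aryl bromide is not activated. The fallback replaces metal catalysis by nucleophilic aromatic substitution and sets out from 4. Its sodium alkoxide (NaH, DMF) and 1,3,5-trifluorobenzene should give the 3,5-difluorophenyl ether F7. The two remaining fluorides would then be displaced by sodium benzyloxide (BnOH, NaH, DMPU, 120 °C; forcing, because each alkoxy group deactivates the ring), which returns to the route at 6.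

## Further compounds

F1 | step 10 | (2R,3R,4RS)-5,7-bis(benzyloxy)-4-hydroxy-2-[3,4,5-tris(benzyloxy)phenyl]chroman-3-yl 3,4,5-tris(benzyloxy)benzoate | O=C(O[C@@H]1C(O)c2c(OCc4ccccc4)cc(OCc4ccccc4)cc2O[C@@H]1c1cc(OCc4ccccc4)c(OCc4ccccc4)c(OCc4ccccc4)c1)c1cc(OCc4ccccc4)c(OCc4ccccc4)c(OCc4ccccc4)c1
F2 | step 9 | tert-butyl{[(1R,2R)-1-[3,5-bis(benzyloxy)phenoxy]-1-[3,4,5-tris(benzyloxy)phenyl]but-3-en-2-yl]oxy}dimethylsilane | C=C[C@@H](O[Si](C)(C)C(C)(C)C)[C@H](Oc1cc(OCc2ccccc2)cc(OCc2ccccc2)c1)c1cc(OCc2ccccc2)c(OCc2ccccc2)c(OCc2ccccc2)c1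
F3 | step 9 | (2S,3R)-3-[3,5-bis(benzyloxy)phenoxy]-2-[(tert-butyldimethylsilyl)oxy]-3-[3,4,5-tris(benzyloxy)phenyl]propanal | O=C[C@@H](O[Si](C)(C)C(C)(C)C)[C@H](Oc1cc(OCc2ccccc2)cc(OCc2ccccc2)c1)c1cc(OCc2ccccc2)c(OCc2ccccc2)c(OCc2ccccc2)c1
F4 | step 9 | (1RS,2R,3R)-3-[3,5-bis(benzyloxy)phenoxy]-2-[(tert-butyldimethylsilyl)oxy]-1-{(2R,3R)-3,5,7-tris(benzyloxy)-2-[3,4,5-tris(benzyloxy)phenyl]chroman-8-yl}-3-[3,4,5-tris(benzyloxy)phenyl]propan-1-ol | OC(c1c(OCc3ccccc3)cc(OCc3ccccc3)c2C[C@@H](OCc3ccccc3)[C@@H](c3cc(OCc4ccccc4)c(OCc4ccccc4)c(OCc4ccccc4)c3)Oc12)[C@@H](O[Si](C)(C)C(C)(C)C)[C@H](Oc1cc(OCc2ccccc2)cc(OCc2ccccc2)c1)c1cc(OCc2ccccc2)c(OCc2ccccc2)c(OCc2ccccc2)c1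
F5 | step 9 | 3-O-(tert-butyldimethylsilyl) analogue of 21 (silyl ether in place of the galloyl ester; 2R,3R,4R and 2'R,3'R) | CC(C)(C)[Si](C)(C)O[C@@H]1[C@@H](c2c(OCc4ccccc4)cc(OCc4ccccc4)c3c2O[C@H](c2cc(OCc4ccccc4)c(OCc4ccccc4)c(OCc4ccccc4)c2)[C@H](OCc4ccccc4)C3)c2c(OCc4ccccc4)cc(OCc4ccccc4)cc2O[C@@H]1c1cc(OCc4ccccc4)c(OCc4ccccc4)c(OCc4ccccc4)c1
F6 | step 9 | (2R,3R,4R)-5,7-bis(benzyloxy)-2-[3,4,5-tris(benzyloxy)phenyl]-4-{(2R,3R)-3,5,7-tris(benzyloxy)-2-[3,4,5-tris(benzyloxy)phenyl]chroman-8-yl}chroman-3-ol | O[C@@H]1[C@@H](c2c(OCc4ccccc4)cc(OCc4ccccc4)c3c2O[C@H](c2cc(OCc4ccccc4)c(OCc4ccccc4)c(OCc4ccccc4)c2)[C@H](OCc4ccccc4)C3)c2c(OCc4ccccc4)cc(OCc4ccccc4)cc2O[C@@H]1c1cc(OCc4ccccc4)c(OCc4ccccc4)c(OCc4ccccc4)c1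
F7 | step 2 | 1,2,3-tris(benzyloxy)-5-[(1R,2R)-1-(3,5-difluorophenoxy)-2-(methoxymethoxy)but-3-en-1-yl]benzene | C=C[C@@H](OCOC)[C@H](Oc1cc(F)cc(F)c1)c1cc(OCc2ccccc2)c(OCc2ccccc2)c(OCc2ccccc2)c1
A1 | alternative 1 | (−)-epigallocatechin 3-O-gallate | O=C(O[C@@H]1Cc2c(O)cc(O)cc2O[C@@H]1c1cc(O)c(O)c(O)c1)c1cc(O)c(O)c(O)c1
A2 | alternative 1 | octa-O-benzyl-4β-methoxy-(−)-epigallocatechin 3-O-gallate (4-methoxy trans to the 3-acyloxy group) | O=C(O[C@@H]1[C@@H](OC)c2c(OCc4ccccc4)cc(OCc4ccccc4)cc2O[C@@H]1c1cc(OCc4ccccc4)c(OCc4ccccc4)c(OCc4ccccc4)c1)c1cc(OCc4ccccc4)c(OCc4ccccc4)c(OCc4ccccc4)c1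
A3 | alternative 2 | [4,6-bis(benzyloxy)-2-hydroxyphenyl]{(2R,3R)-3,5,7-tris(benzyloxy)-2-[3,4,5-tris(benzyloxy)phenyl]chroman-8-yl}methanol (carbinol epimers) | OC(c1c(O)cc(OCc2ccccc2)cc1OCc1ccccc1)c1c(OCc3ccccc3)cc(OCc3ccccc3)c2C[C@@H](OCc3ccccc3)[C@@H](c3cc(OCc4ccccc4)c(OCc4ccccc4)c(OCc4ccccc4)c3)Oc12
A4 | alternative 2 | (Z)-2-[3,4,5-tris(benzyloxy)phenyl]ethenyl 3,4,5-tris(benzyloxy)benzoate | O=C(O/C=C\c1cc(OCc2ccccc2)c(OCc2ccccc2)c(OCc2ccccc2)c1)c1cc(OCc2ccccc2)c(OCc2ccccc2)c(OCc2ccccc2)c1
A5 | alternative 3 | (2R)-5,7-bis(benzyloxy)-2-[3,4,5-tris(benzyloxy)phenyl]chroman-3-one | O=C1Cc2c(OCc3ccccc3)cc(OCc3ccccc3)cc2O[C@@H]1c1cc(OCc2ccccc2)c(OCc2ccccc2)c(OCc2ccccc2)c1
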